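The seven-membered ring is closed last, at C1–C10. The methyl-bearing fusion carbon C1 sits β to C4 of the five-membered ring, so the C4 carbinol is treated as a latent cyclopentenone carbonyl, while ring methylene C10 and its oxygenated neighbour C9 are taken as the attacking end and the substituted middle carbon of an allylsilane. One Lewis-acid Hosomi–Sakurai conjugate addition then forms C1–C10, the quaternary centre C1 and, after protonation, the trans fusion at C5, leaving a C4 ketone and a C9 methylene as handles. The precursor is a 3-methylcyclopent-2-enone bearing at C5 a C6–C10 arm with silyl-protected C6 and C8 carbinols and a terminal 2-(silylmethyl)allyl unit.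

Key step: step 8

Remark: core atoms are numbered C1 (methyl-bearing fusion carbon), C2, C3, C4 (isopropyl carbinol), C5 (fusion CH), C6 (aroyloxy CH), C7, C8 (methyl carbinol), C9 (CHOH), C10 (CH2 on C1).
Assumption: compounds 1, 3 and 20 are taken as purchasable catalogue compounds; C8 is drawn from the chiral pool and is never touched.

Step 1
Reactants: 1 (S)-citramalic acid, (2S)-2-hydroxy-2-methylbutanedioic acid
Product: 2 2-[(4S)-2,2,4-trimethyl-5-oxo-1,3-dioxolan-4-yl]acetic acid
Conditions: Me2C(OMe)2, TsOH (cat.), rt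
Reagents that add atoms: 2,2-dimethoxypropane, COC(C)(C)OC
Why: Acid-catalysed acetonide (dioxolanone) formation ties the tertiary hydroxyl to the adjacent carboxyl (future C9) in a five-membered ring, leaves the CH2CO2H arm (future C7–C6) free and carries the C8 stereocentre over unchanged.

Step 2
Reactants: 3 2-bromo-3-methylcyclopent-2-en-1-one
Product: 4 6-bromo-7-methyl-1,4-dioxaspiro[4.4]non-6-ene
Conditions: HOCH2CH2OH, TsOH (cat.), benzene, reflux, Dean–Stark trap
Reagents that add atoms: ethylene glycol, OCCO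
Why: Acid-catalysed ketalisation with azeotropic removal of water masks the carbonyl so that the bromoalkene can act as an α-ketovinyl anion equivalent; no stereocentre is formed.

Step 3
Reactants: 2 2-[(4S)-2,2,4-trimethyl-5-oxo-1,3-dioxolan-4-yl]acetic acid; 4 6-bromo-7-methyl-1,4-dioxaspiro[4.4]non-6-ene
Product: 8 (5S)-2,2,5-trimethyl-5-[2-(7-methyl-1,4-dioxaspiro[4.4]non-6-en-6-yl)-2-oxoethyl]-1,3-dioxolan-4-one, via acid chloride 5 (not isolated), via alkenyllithium 6 (not isolated), via alkenylzinc chloride 7 (not isolated)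
Conditions: 2, (COCl)2, DMF (cat.), CH2Cl2, 0 °C to rt, evaporate; separately 4, n-BuLi, THF, −78 °C, then ZnCl2, −78 to 0 °C; combine, Pd(PPh3)4 (5 mol%), THF, 0 °C to rt
Reagents that add atoms: none
Why: Bromine–lithium exchange, transmetalation to zinc and Negishi acylation catalysed by zerovalent palladium join C5 to C6 directly at the ketone oxidation level, the organozinc being too unreactive to attack the dioxolanone that masks O8 and C9.

Step 4
Reactants: 8 (5S)-2,2,5-trimethyl-5-[2-(7-methyl-1,4-dioxaspiro[4.4]non-6-en-6-yl)-2-oxoethyl]-1,3-dioxolan-4-one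
Product: 10 (3S,5S)-3-hydroxy-3-methyl-5-(7-methyl-1,4-dioxaspiro[4.4]non-6-en-6-yl)oxolan-2-one, via hydroxy dioxolanone 9 (not isolated)
Conditions: (R)-2-methyl-CBS-oxazaborolidine (0.2 equiv), BH3·SMe2, THF, −30 °C; MeOH; then DBU (0.1 equiv), CH2Cl2, rt
Reagents that add atoms: none
Why: Corey–Bakshi–Shibata reduction, with the tetrasubstituted alkenyl group as the large and C7H2 as the small substituent, should set 6S under catalyst control, and the new hydroxyl then opens the activated dioxolanone in a 5-exo-trig translactonisation that releases acetone and frees the C8 hydroxyl.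

Step 5
Reactants: 10 (3S,5S)-3-hydroxy-3-methyl-5-(7-methyl-1,4-dioxaspiro[4.4]non-6-en-6-yl)oxolan-2-one
Product: 11 (3S,5S)-3-methyl-5-(7-methyl-1,4-dioxaspiro[4.4]non-6-en-6-yl)-3-[(triethylsilyl)oxy]oxolan-2-one
Conditions: Et3SiCl, imidazole, DMAP (cat.), DMF, rt to 40 °C
Reagents that add atoms: chlorotriethylsilane, CC[Si](Cl)(CC)CC
Why: Silyl ether formation under non-acidic conditions protects the tertiary α-hydroxyl of the lactone (O8) without disturbing the allylic ketal.

Step 6
Reactants: 11 (3S,5S)-3-methyl-5-(7-methyl-1,4-dioxaspiro[4.4]non-6-en-6-yl)-3-[(triethylsilyl)oxy]oxolan-2-one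
Product: 14 2-[(1S,3S)-1-hydroxy-3-methyl-3-[(triethylsilyl)oxy]-4-[(trimethylsilyl)methyl]pent-4-en-1-yl]-3-methylcyclopent-2-en-1-one, via bis(silylmethyl) carbinol 12 (not isolated), via ketal allylsilane 13 (not isolated)
Conditions: Me3SiCH2MgCl (5 equiv), CeCl3 (5 equiv), THF, −78 °C to rt; aq. NH4Cl; crude with SiO2, CH2Cl2, rt; then PPTS, acetone/H2O, rt
Reagents that add atoms: (trimethylsilyl)methylmagnesium chloride, C[Si](C)(C)C[Mg]Cl; water, O
Why: Double addition of the non-basic silylmethylcerium reagent to the lactone carbonyl (C9, no α-hydrogen) followed by acid-induced Peterson olefination of the tertiary β-hydroxysilane is the standard conversion of an ester into a 2-substituted allylsilane, and the same mild acid hydrolyses the allylic ketal to uncover the enone.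

Step 7
Reactants: 14 2-[(1S,3S)-1-hydroxy-3-methyl-3-[(triethylsilyl)oxy]-4-[(trimethylsilyl)methyl]pent-4-en-1-yl]-3-methylcyclopent-2-en-1-one
Product: 15 2-[(1S,3S)-1-[(tert-butyldimethylsilyl)oxy]-3-methyl-3-[(triethylsilyl)oxy]-4-[(trimethylsilyl)methyl]pent-4-en-1-yl]-3-methylcyclopent-2-en-1-one
Conditions: TBSCl, imidazole, DMF, rt
Reagents that add atoms: tert-butyldimethylsilyl chloride, CC(C)(C)[Si](C)(C)Cl
Why: Standard silylation of the secondary allylic alcohol removes the acidic proton and gives O6 a bulky, poorly leaving group for the Lewis-acid step.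

Step 8
Reactants: 15 2-[(1S,3S)-1-[(tert-butyldimethylsilyl)oxy]-3-methyl-3-[(triethylsilyl)oxy]-4-[(trimethylsilyl)methyl]pent-4-en-1-yl]-3-methylcyclopent-2-en-1-one
Product: 17 (3aR,6S,8S,8aS)-8-[(tert-butyldimethylsilyl)oxy]-3a,6-dimethyl-5-methylidene-6-[(triethylsilyl)oxy]octahydroazulen-1(2H)-one, via aluminium enolate 16 (not isolated)
Conditions: EtAlCl2 (2.5 equiv), CH2Cl2, −78 to −40 °C; quench at −78 °C with MeOH, then aq. NaHCO3
Reagents that add atoms: none
Why: EtAlCl2 binds the C4 carbonyl, the allylsilane terminus C10 adds to the now electrophilic C1 while the charge developing at C9 is held by the β-silicon, and chloride then takes the Me3Si group, which leaves the C9 exocyclic methylene and the aluminium enolate 16 that is protonated at C5 on quench. The reaction type is the intramolecular Hosomi–Sakurai conjugate allylation of a cycloalkenone by a tethered 2-substituted allylsilane, the established Lewis-acid route to fused seven-membered rings with an angular quaternary carbon. The seven-membered ring (C1, C5, C6, C7, C8, C9, C10) closes 7-endo-trig with respect to the C1=C5 enone bond, the allylsilane reacting in its usual anti SE2' sense. C1 is set by C6: allylic 1,3-strain with the C1 methyl holds H6 in the enone plane, so C7 with the tether lies on one face and the O6 silyl ether on the other, C10 can reach C1 only from the tether face, and 6S therefore gives 1R, the quaternary C8 with its two similar-sized groups not being expected to override this. C5 is set on quench by protonation of 16 on the face away from the angular methyl, and the resulting trans-fused ketone is also the isomer with the C4 carbonyl and O6 trans-diequatorial on the seven-membered ring, so kinetic and thermodynamic preferences should agree. The step needs 1,4- over 1,2-addition and ring closure over β-elimination of silyloxide from C6 or ionisation of the tertiary allylic ether at C8, which the Lewis-acid (not fluoride) activation, the low temperature, the proton-scavenging ethylaluminium reagent and the bulky, poorly leaving silyl ethers should secure.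

Step 9
Reactants: 17 (3aR,6S,8S,8aS)-8-[(tert-butyldimethylsilyl)oxy]-3a,6-dimethyl-5-methylidene-6-[(triethylsilyl)oxy]octahydroazulen-1(2H)-one
Product: 18 (1R,3aR,6S,8S,8aS)-8-[(tert-butyldimethylsilyl)oxy]-3a,6-dimethyl-5-methylidene-1-(propan-2-yl)-6-[(triethylsilyl)oxy]decahydroazulen-1-ol
Conditions: iPrMgCl, CeCl3, THF, −78 to 0 °C
Reagents that add atoms: isopropylmagnesium chloride, CC(C)[Mg]Cl
Why: Organocerium 1,2-addition suppresses enolisation and hydride transfer, and the reagent should approach C4 from the face of H5, anti to both the pseudoaxial angular methyl on C1 and the C6 branch on C5, which places the isopropyl group trans to the methyl and gives 4R.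

Step 10
Reactants: 18 (1R,3aR,6S,8S,8aS)-8-[(tert-butyldimethylsilyl)oxy]-3a,6-dimethyl-5-methylidene-1-(propan-2-yl)-6-[(triethylsilyl)oxy]decahydroazulen-1-ol
Product: 19 (1R,3aR,6S,8S,8aS)-3a,6-dimethyl-5-methylidene-1-(propan-2-yl)decahydroazulene-1,6,8-triol
Conditions: Bu4NF, THF, rt to 50 °C
Reagents that add atoms: none
Why: Fluoride-mediated desilylation removes both silyl ethers in one operation at a stage where the molecule holds no carbonyl or ester that base could harm.

Step 11
Reactants: 19 (1R,3aR,6S,8S,8aS)-3a,6-dimethyl-5-methylidene-1-(propan-2-yl)decahydroazulene-1,6,8-triol; 20 4-(benzyloxy)benzoyl chloride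
Product: 21 (3R,3aS,4S,6S,8aR)-3,6-dihydroxy-6,8a-dimethyl-7-methylidene-3-(propan-2-yl)decahydroazulen-4-yl 4-(benzyloxy)benzoate
Conditions: Et3N, DMAP, CH2Cl2, 0 °C to rt
Reagents that add atoms: none
Why: DMAP-catalysed acylation (esterification) picks the single secondary, equatorial hydroxyl at C6, since the tertiary hydroxyls at C4 and C8 do not acylate under these conditions.

Step 12
Reactants: 21 (3R,3aS,4S,6S,8aR)-3,6-dihydroxy-6,8a-dimethyl-7-methylidene-3-(propan-2-yl)decahydroazulen-4-yl 4-(benzyloxy)benzoate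
Product: 22 (3R,3aS,4S,6S,8aR)-3,6-dihydroxy-6,8a-dimethyl-7-oxo-3-(propan-2-yl)decahydroazulen-4-yl 4-(benzyloxy)benzoate
Conditions: O3, CH2Cl2/MeOH, −78 °C; Me2S, −78 °C to rt
Reagents that add atoms: ozone, [O-][O+]=O
Why: Ozonolysis with reductive work-up cleaves the only alkene, the 1,1-disubstituted exocyclic methylene, much faster than it attacks the ester-deactivated arene or the benzyl ether, and so unmasks the C9 ketone.

Step 13
Reactants: 22 (3R,3aS,4S,6S,8aR)-3,6-dihydroxy-6,8a-dimethyl-7-oxo-3-(propan-2-yl)decahydroazulen-4-yl 4-(benzyloxy)benzoate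
Product: 23 (3R,3aS,4S,6S,7S,8aR)-3,6,7-trihydroxy-6,8a-dimethyl-3-(propan-2-yl)decahydroazulen-4-yl 4-(benzyloxy)benzoate
Conditions: Me4NBH(OAc)3, MeCN/AcOH, −20 °C to rt
Reagents that add atoms: none
Why: In this hydroxyl-directed reduction of the Evans–Saksena type, exchange of an acetate for the tertiary C8 hydroxyl gives an alkoxyborohydride that delivers hydride to C9 from the face of O8, so the new hydroxyl emerges trans to O8 (9S), while the ester is inert to this weak hydride donor.

Step 14
Reactants: 23 (3R,3aS,4S,6S,7S,8aR)-3,6,7-trihydroxy-6,8a-dimethyl-3-(propan-2-yl)decahydroazulen-4-yl 4-(benzyloxy)benzoate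
Product: 24 (3R,3aS,4S,6S,7S,8aR)-3,6,7-trihydroxy-6,8a-dimethyl-3-(propan-2-yl)decahydroazulen-4-yl 4-hydroxybenzoate
Conditions: H2 (1 atm), Pd/C, EtOAc, rt
Reagents that add atoms: none
Why: Hydrogenolysis of the benzyl aryl ether frees the phenol under neutral conditions that touch neither the aryl ester nor any stereocentre, the molecule holding no other reducible group.

Compound list
1 | (S)-citramalic acid, (2S)-2-hydroxy-2-methylbutanedioic acid | C[C@](O)(CC(=O)O)C(=O)O | starting material
2 | 2-[(4S)-2,2,4-trimethyl-5-oxo-1,3-dioxolan-4-yl]acetic acid | C[C@@]1(CC(=O)O)OC(C)(C)OC1=O | intermediate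
3 | 2-bromo-3-methylcyclopent-2-en-1-one | CC1=C(Br)C(=O)CC1 | starting material
4 | 6-bromo-7-methyl-1,4-dioxaspiro[4.4]non-6-ene | CC1=C(Br)C2(CC1)OCCO2 | intermediate
5 | 2-[(4S)-2,2,4-trimethyl-5-oxo-1,3-dioxolan-4-yl]acetyl chloride | C[C@@]1(CC(=O)Cl)OC(C)(C)OC1=O | intermediate
6 | (7-methyl-1,4-dioxaspiro[4.4]non-6-en-6-yl)lithium | [Li]C1=C(C)CCC12OCCO2 | intermediate
7 | chloro(7-methyl-1,4-dioxaspiro[4.4]non-6-en-6-yl)zinc | Cl[Zn]C1=C(C)CCC12OCCO2 | intermediate
8 | (5S)-2,2,5-trimethyl-5-[2-(7-methyl-1,4-dioxaspiro[4.4]non-6-en-6-yl)-2-oxoethyl]-1,3-dioxolan-4-one | C[C@@]1(CC(=O)C2=C(C)CCC23OCCO3)OC(C)(C)OC1=O | intermediate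
9 | (5S)-5-[(2S)-2-hydroxy-2-(7-methyl-1,4-dioxaspiro[4.4]non-6-en-6-yl)ethyl]-2,2,5-trimethyl-1,3-dioxolan-4-one | C[C@@]1(C[C@H](O)C2=C(C)CCC23OCCO3)OC(C)(C)OC1=O | intermediate
10 | (3S,5S)-3-hydroxy-3-methyl-5-(7-methyl-1,4-dioxaspiro[4.4]non-6-en-6-yl)oxolan-2-one | C[C@]1(O)C[C@H](OC1=O)C2=C(C)CCC23OCCO3 | intermediate
11 | (3S,5S)-3-methyl-5-(7-methyl-1,4-dioxaspiro[4.4]non-6-en-6-yl)-3-[(triethylsilyl)oxy]oxolan-2-one | C[C@]1(O[Si](CC)(CC)CC)C[C@H](OC1=O)C2=C(C)CCC23OCCO3 | intermediate
12 | (1S,3S)-3-methyl-1-(7-methyl-1,4-dioxaspiro[4.4]non-6-en-6-yl)-3-[(triethylsilyl)oxy]-5-(trimethylsilyl)-4-[(trimethylsilyl)methyl]pentane-1,4-diol | C[C@](O[Si](CC)(CC)CC)(C[C@H](O)C1=C(C)CCC12OCCO2)C(O)(C[Si](C)(C)C)C[Si](C)(C)C | intermediate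
13 | (1S,3S)-3-methyl-1-(7-methyl-1,4-dioxaspiro[4.4]non-6-en-6-yl)-3-[(triethylsilyl)oxy]-4-[(trimethylsilyl)methyl]pent-4-en-1-ol | C[C@](O[Si](CC)(CC)CC)(C[C@H](O)C1=C(C)CCC12OCCO2)C(=C)C[Si](C)(C)C | intermediate
14 | 2-[(1S,3S)-1-hydroxy-3-methyl-3-[(triethylsilyl)oxy]-4-[(trimethylsilyl)methyl]pent-4-en-1-yl]-3-methylcyclopent-2-en-1-one | C[C@](O[Si](CC)(CC)CC)(C[C@H](O)C1=C(C)CCC1=O)C(=C)C[Si](C)(C)C | intermediate
15 | 2-[(1S,3S)-1-[(tert-butyldimethylsilyl)oxy]-3-methyl-3-[(triethylsilyl)oxy]-4-[(trimethylsilyl)methyl]pent-4-en-1-yl]-3-methylcyclopent-2-en-1-one (precursor of the key step) | CC1=C(C(=O)CC1)[C@@H](O[Si](C)(C)C(C)(C)C)C[C@](C)(O[Si](CC)(CC)CC)C(=C)C[Si](C)(C)C | intermediate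
16 | chloro(ethyl)aluminium enolate of 17 (O4–Al, C4=C5) | CC[Al](Cl)OC=1CC[C@]2(C)CC(=C)[C@@](C)(O[Si](CC)(CC)CC)C[C@H](O[Si](C)(C)C(C)(C)C)C=12 | intermediate
17 | (3aR,6S,8S,8aS)-8-[(tert-butyldimethylsilyl)oxy]-3a,6-dimethyl-5-methylidene-6-[(triethylsilyl)oxy]octahydroazulen-1(2H)-one (trans-fused product of the key step) | O=C1CC[C@]2(C)CC(=C)[C@@](C)(O[Si](CC)(CC)CC)C[C@H](O[Si](C)(C)C(C)(C)C)[C@@H]12 | intermediate
18 | (1R,3aR,6S,8S,8aS)-8-[(tert-butyldimethylsilyl)oxy]-3a,6-dimethyl-5-methylidene-1-(propan-2-yl)-6-[(triethylsilyl)oxy]decahydroazulen-1-ol | CC(C)[C@]1(O)CC[C@]2(C)CC(=C)[C@@](C)(O[Si](CC)(CC)CC)C[C@H](O[Si](C)(C)C(C)(C)C)[C@H]21 | intermediate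
19 | (1R,3aR,6S,8S,8aS)-3a,6-dimethyl-5-methylidene-1-(propan-2-yl)decahydroazulene-1,6,8-triol | CC(C)[C@]1(O)CC[C@]2(C)CC(=C)[C@@](C)(O)C[C@H](O)[C@H]21 | intermediate
20 | 4-(benzyloxy)benzoyl chloride | O=C(Cl)c1ccc(OCc2ccccc2)cc1 | starting material
21 | (3R,3aS,4S,6S,8aR)-3,6-dihydroxy-6,8a-dimethyl-7-methylidene-3-(propan-2-yl)decahydroazulen-4-yl 4-(benzyloxy)benzoate | CC(C)[C@]1(O)CC[C@]2(C)CC(=C)[C@@](C)(O)C[C@H](OC(=O)c3ccc(OCc4ccccc4)cc3)[C@H]21 | intermediate
22 | (3R,3aS,4S,6S,8aR)-3,6-dihydroxy-6,8a-dimethyl-7-oxo-3-(propan-2-yl)decahydroazulen-4-yl 4-(benzyloxy)benzoate | CC(C)[C@]1(O)CC[C@]2(C)CC(=O)[C@@](C)(O)C[C@H](OC(=O)c3ccc(OCc4ccccc4)cc3)[C@H]21 | intermediate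
23 | (3R,3aS,4S,6S,7S,8aR)-3,6,7-trihydroxy-6,8a-dimethyl-3-(propan-2-yl)decahydroazulen-4-yl 4-(benzyloxy)benzoate | CC(C)[C@]1(O)CC[C@]2(C)C[C@H](O)[C@@](C)(O)C[C@H](OC(=O)c3ccc(OCc4ccccc4)cc3)[C@H]21 | intermediate
24 | (3R,3aS,4S,6S,7S,8aR)-3,6,7-trihydroxy-6,8a-dimethyl-3-(propan-2-yl)decahydroazulen-4-yl 4-hydroxybenzoate | CC(C)[C@]1(O)CC[C@]2(C)C[C@H](O)[C@@](C)(O)C[C@H](OC(=O)c3ccc(O)cc3)[C@H]21 | target

Total step count: 14. Longest linear sequence: 13 steps (from 1 through steps 1 and 3–14; the branch from 3 through steps 2–14 is equally long).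

Steps most likely to fail

Step 8. After ring closure the aluminium enolate may expel the O6 silyloxide as the mixture warms, the stoichiometric Lewis acid may ionise the tertiary allylic silyl ether at C8 before the allylsilane engages, or the enolate may be protonated on the methyl face to give the cis ring fusion. The fallback sets out from 15 and runs the same bond formation as a silicon-transfer, Mukaiyama–Michael-type conjugate allylation with catalytic Me3SiNTf2 and 2,6-di-tert-butylpyridine in CH2Cl2 at −78 °C. The silyl group that leaves carbon ends on the C4 oxygen, so no metal enolate exists, and the neutral trimethylsilyl enol ether F1 should be isolable. F1 is then ketonised in a separate operation with citric acid in MeOH/THF at 0 °C, where the enol is protonated from the open face and the ketone can settle into the trans-diequatorial arrangement. The route is rejoined at 17.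

Step 13. The acetoxyborohydride may fail to exchange onto the hindered tertiary C8 hydroxyl, so that hydride arrives externally on the wrong face (poor facial selectivity, cis-8,9-diol). The fallback sets out from 22 and replaces substrate-directed delivery by reagent control. Corey–Bakshi–Shibata reduction with (R)-2-methyl-CBS-oxazaborolidine (1 equiv) and excess BH3·SMe2 in THF at −20 °C, with the free hydroxyls carried as borates, reads the quaternary C8 as the large and C10H2 as the small substituent and predicts 9S. It comes back at 23 and makes no new compound.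

Step 6. The second addition of the silylmethyl reagent to the ketone flanked by the quaternary C8 may stall (incomplete conversion), or the allylsilane may be protodesilylated during the acid treatments. The fallback sets out from 11. One equivalent of Me3SiCH2Li in THF at −78 °C opens the lactone once to give the β-silyl ketone F2, which is silylated at O6 with TBSCl and imidazole in DMF to give the silyl ether F3. Tebbe methylenation (Cp2Ti(CH2)(Cl)AlMe2, THF, pyridine, −40 °C to rt), a non-basic olefination that tolerates hindered, enolisable ketones, gives the allylsilane F4. PPTS in acetone/H2O then removes the ketal and the route is rejoined at 15, so that steps 6 and 7 are both replaced.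

Further compounds
F1 | step 8 | (4S,6S,8aR)-4-[(tert-butyldimethylsilyl)oxy]-6,8a-dimethyl-7-methylidene-6-[(triethylsilyl)oxy]-3-[(trimethylsilyl)oxy]-1,2,4,5,6,7,8,8a-octahydroazulene | C[Si](C)(C)OC=1CC[C@]2(C)CC(=C)[C@@](C)(O[Si](CC)(CC)CC)C[C@H](O[Si](C)(C)C(C)(C)C)C=12
F0 | step 13 | none | none
F2 | step 6 | (3S,5S)-5-hydroxy-3-methyl-5-(7-methyl-1,4-dioxaspiro[4.4]non-6-en-6-yl)-3-[(triethylsilyl)oxy]-1-(trimethylsilyl)pentan-2-one | C[C@](O[Si](CC)(CC)CC)(C[C@H](O)C1=C(C)CCC12OCCO2)C(=O)C[Si](C)(C)C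
F3 | step 6 | (3S,5S)-5-[(tert-butyldimethylsilyl)oxy]-3-methyl-5-(7-methyl-1,4-dioxaspiro[4.4]non-6-en-6-yl)-3-[(triethylsilyl)oxy]-1-(trimethylsilyl)pentan-2-one | C[C@](O[Si](CC)(CC)CC)(C[C@H](O[Si](C)(C)C(C)(C)C)C1=C(C)CCC12OCCO2)C(=O)C[Si](C)(C)C
F4 | step 6 | 6-[(1S,3S)-1-[(tert-butyldimethylsilyl)oxy]-3-methyl-3-[(triethylsilyl)oxy]-4-[(trimethylsilyl)methyl]pent-4-en-1-yl]-7-methyl-1,4-dioxaspiro[4.4]non-6-ene | C[C@](O[Si](CC)(CC)CC)(C[C@H](O[Si](C)(C)C(C)(C)C)C1=C(C)CCC12OCCO2)C(=C)C[Si](C)(C)C
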